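Retrosynthesis: with C4 taken back to the carbinol, the aryl ether bond O1–C8a of ring C is cut first, then C2–C3 (Claisen condensation), C3–C4 (methyl addition to a ring A aldehyde) and the two aryl–prenyl bonds at C8 and C3'.
Forward: a prenylated 2-bromoaryl methyl ketone (ring A) and a prenylated benzoate (ring B) are made separately, joined at C2–C3 to a 1,3-diketone and reduced to the anti-1,3-diol; ring C, the only ring built, closes last at O1–C8a.
Enabling feature: O1 links the sp3 stereocentre C2 to the ring A carbon C8a, so closing ring C from the aryl side never touches the C2–O bond.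
Stereochemistry: C2 (S) comes from catalyst-controlled Noyori transfer hydrogenation with RuCl[(S,S)-TsDPEN](p-cymene) and is carried through with retention; the C4 carbinol set in the same step is a temporary centre and is oxidised away.
End game: oxidation at C4, then acid removal of three MOM ethers.

Key step: step 10

Remark: atoms are numbered as in the flavanone (O1, C2, C3, C4, C4a, C8, C8a; primed numbers for ring B); diketone 15 is drawn as the diketo tautomer although the enol should predominate, and alcohol 9 is racemic.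

Step 1
Reactants: 1 2-bromo-4-hydroxybenzaldehyde
Product: 2 2-bromo-4-(methoxymethoxy)benzaldehyde
Conditions: MOMCl, i-Pr2NEt, CH2Cl2, 0 °C to rt
Reagents that add atoms: chloromethyl methyl ether (MOMCl), COCCl
Why: Williamson-type O-alkylation of the acidic para-formyl phenol gives a MOM ether that withstands amide bases, organometallics and hot carbonate and later helps to direct the ring lithiation.

Step 2
Reactants: 2 2-bromo-4-(methoxymethoxy)benzaldehyde
Product: 3 2-bromo-1-(dimethoxymethyl)-4-(methoxymethoxy)benzene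
Conditions: HC(OMe)3, PPTS (cat.), MeOH, rt
Reagents that add atoms: trimethyl orthoformate, COC(OC)OC
Why: Acid-catalysed acetalisation, driven by the orthoester, masks the aldehyde against the base and aryl-metal species of step 3, and PPTS at room temperature should be too weak to cleave the aryl MOM ether.

Step 3
Reactants: 3 2-bromo-1-(dimethoxymethyl)-4-(methoxymethoxy)benzene; 4 prenyl bromide
Product: 8 2-bromo-4-(methoxymethoxy)-3-(3-methylbut-2-en-1-yl)benzaldehyde, via aryllithium 5 (not isolated), via arylcopper 6 (not isolated), via prenylated acetal 7 (not isolated)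
Conditions: LiN(i-Pr)2, THF, −78 °C; CuBr·SMe2, −78 °C; prenyl bromide, −78 to 0 °C; then 1 M aq. HCl, THF, rt
Reagents that add atoms: water, O
Why: Directed ortho-metalation removes the most acidic ring proton, the one flanked by bromine and the chelating MOM ether, without bromine–lithium exchange; the ortho-bromoaryllithium should be stable at −78 °C, its arylcopper should substitute prenyl bromide at the CH2 terminus (SN2 rather than SN2'), and dilute acid then hydrolyses the labile benzaldehyde acetal while the MOM ether stays.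

Step 4
Reactants: 8 2-bromo-4-(methoxymethoxy)-3-(3-methylbut-2-en-1-yl)benzaldehyde
Product: 9 rac-1-[2-bromo-4-(methoxymethoxy)-3-(3-methylbut-2-en-1-yl)phenyl]ethan-1-ol
Conditions: MeMgBr, THF, −78 to 0 °C; aq. NH4Cl work-up
Reagents that add atoms: methylmagnesium bromide, C[Mg]Br
Why: Grignard 1,2-addition to the aldehyde forms the C3–C4 bond, MeMgBr does not exchange with the aryl bromide, and the racemic carbinol is of no consequence because it is oxidised in step 5.

Step 5
Reactants: 9 rac-1-[2-bromo-4-(methoxymethoxy)-3-(3-methylbut-2-en-1-yl)phenyl]ethan-1-ol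
Product: 10 1-[2-bromo-4-(methoxymethoxy)-3-(3-methylbut-2-en-1-yl)phenyl]ethan-1-one
Conditions: Dess–Martin periodinane, CH2Cl2, rt
Reagents that add atoms: none
Why: Dess–Martin oxidation of a secondary benzylic alcohol runs under near-neutral conditions that leave the prenyl alkene, the aryl bromide and the MOM ether untouched.

Step 6
Reactants: 11 methyl 3-bromo-4,5-dihydroxybenzoate
Product: 12 methyl 3-bromo-4,5-bis(methoxymethoxy)benzoate
Conditions: MOMCl, i-Pr2NEt, CH2Cl2, 0 °C to rt
Reagents that add atoms: chloromethyl methyl ether (MOMCl), COCCl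
Why: Double Williamson-type MOM protection of the catechol removes both acidic protons before the organozinc coupling and the enolate chemistry.

Step 7
Reactants: 12 methyl 3-bromo-4,5-bis(methoxymethoxy)benzoate; 4 prenyl bromide
Product: 14 methyl 3,4-bis(methoxymethoxy)-5-(3-methylbut-2-en-1-yl)benzoate, via prenylzinc bromide 13 (not isolated)
Conditions: 4, Zn dust, LiCl, THF, 0 °C to rt; then 12, Pd(OAc)2 (cat.), CPhos (cat.), THF, rt
Reagents that add atoms: none
Why: Negishi coupling, in which zerovalent palladium inserts into the aryl bromide, the allylic zinc reagent transmetalates and the bulky biarylphosphine makes reductive elimination at the CH2 terminus faster than allyl transposition, should give the linear prenyl arene while the methyl ester is inert to the zinc reagent at room temperature.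

Step 8
Reactants: 10 1-[2-bromo-4-(methoxymethoxy)-3-(3-methylbut-2-en-1-yl)phenyl]ethan-1-one; 14 methyl 3,4-bis(methoxymethoxy)-5-(3-methylbut-2-en-1-yl)benzoate
Product: 15 1-[3,4-bis(methoxymethoxy)-5-(3-methylbut-2-en-1-yl)phenyl]-3-[2-bromo-4-(methoxymethoxy)-3-(3-methylbut-2-en-1-yl)phenyl]propane-1,3-dione
Conditions: NaH, THF, 60 °C; then AcOH
Reagents that add atoms: none
Why: Crossed Claisen condensation of the only enolisable partner (the methyl ketone) with the non-enolisable benzoate forms C2–C3 and is driven by deprotonation of the 1,3-diketone, which without copper should not displace the ortho bromide at this temperature.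

Step 9
Reactants: 15 1-[3,4-bis(methoxymethoxy)-5-(3-methylbut-2-en-1-yl)phenyl]-3-[2-bromo-4-(methoxymethoxy)-3-(3-methylbut-2-en-1-yl)phenyl]propane-1,3-dione
Product: 17 (1S,3S)-1-[3,4-bis(methoxymethoxy)-5-(3-methylbut-2-en-1-yl)phenyl]-3-[2-bromo-4-(methoxymethoxy)-3-(3-methylbut-2-en-1-yl)phenyl]propane-1,3-diol, via hydroxy ketone 16 (not isolated)
Conditions: RuCl[(S,S)-TsDPEN](p-cymene) (cat.), HCO2H/Et3N (5:2), DMF, 40 °C
Reagents that add atoms: none
Why: Noyori asymmetric transfer hydrogenation reduces each aryl ketone under catalyst control, the (S,S)-diamine ligand placing the aryl group under the η6-arene so that hydride adds to the face giving the S carbinol at C2 and again at C4 (the unhindered ring B carbonyl is expected to go first), which makes the anti-diol, turns a wrong second event into a separable syn diastereomer instead of the enantiomer, and leaves alkenes and the C–Br bond alone.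

Step 10
Reactants: 17 (1S,3S)-1-[3,4-bis(methoxymethoxy)-5-(3-methylbut-2-en-1-yl)phenyl]-3-[2-bromo-4-(methoxymethoxy)-3-(3-methylbut-2-en-1-yl)phenyl]propane-1,3-diol
Product: 18 (2S,4S)-2-[3,4-bis(methoxymethoxy)-5-(3-methylbut-2-en-1-yl)phenyl]-7-(methoxymethoxy)-8-(3-methylbut-2-en-1-yl)chroman-4-ol
Conditions: CuI (10 mol %), 3,4,7,8-tetramethyl-1,10-phenanthroline (20 mol %), Cs2CO3, toluene, 110 °C
Reagents that add atoms: none
Why: Cs2CO3 and ligated monovalent copper turn the diol into a copper alkoxide, copper inserts into the C8a–Br bond to give a trivalent aryl copper alkoxide held as a seven-membered cupracycle through the C2 oxygen, and reductive elimination forms O1–C8a and returns monovalent copper. The closest known reaction type is the intramolecular Ullmann-type (or palladium-catalysed) etherification of 3-(2-haloaryl)propan-1-ols to 2-substituted chromans, which keeps the carbinol configuration. Ring C (O1, C2, C3, C4, C4a, C8a) closes in a 6-exo mode on the aromatic carbon C8a, the six-membered ring arising by contraction of the metallacycle. No stereocentre is formed: neither C2–O nor C4–O is broken, so both keep the S configuration from step 9 and the anti-diol becomes the 2,4-cis-flavan-4-ol. The selectivity needed is between the two hydroxyls and against loss of bromine: the C4 hydroxyl could only close a strained four-membered ring, so ring size sends the coupling to the C2 oxygen, and keeping C4 at the alcohol level shuts off the retro-aldol and E1cB pathways that a β-hydroxy ketone would follow under hot carbonate.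

Step 11
Reactants: 18 (2S,4S)-2-[3,4-bis(methoxymethoxy)-5-(3-methylbut-2-en-1-yl)phenyl]-7-(methoxymethoxy)-8-(3-methylbut-2-en-1-yl)chroman-4-ol
Product: 19 (2S)-2-[3,4-bis(methoxymethoxy)-5-(3-methylbut-2-en-1-yl)phenyl]-7-(methoxymethoxy)-8-(3-methylbut-2-en-1-yl)chroman-4-one
Conditions: Dess–Martin periodinane, CH2Cl2, 0 °C to rt
Reagents that add atoms: none
Why: Dess–Martin oxidation of the benzylic C4 carbinol gives the flavanone without base, so the C2 centre cannot be lost through ring opening to the chalcone, and the prenyl groups and MOM ethers are not affected.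

Step 12
Reactants: 19 (2S)-2-[3,4-bis(methoxymethoxy)-5-(3-methylbut-2-en-1-yl)phenyl]-7-(methoxymethoxy)-8-(3-methylbut-2-en-1-yl)chroman-4-one
Product: 20 (2S)-2-[3,4-dihydroxy-5-(3-methylbut-2-en-1-yl)phenyl]-7-hydroxy-8-(3-methylbut-2-en-1-yl)chroman-4-one
Conditions: 3 M HCl in MeOH, 40 °C
Reagents that add atoms: none
Why: Acid-catalysed acetal exchange with methanol removes the three MOM ethers, a standard deprotection for prenylated flavanones that avoids base-induced ring opening at C2 and, if stopped at full conversion, should come before cyclisation of a prenyl group onto its neighbouring phenol.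

Compound list
1 | 2-bromo-4-hydroxybenzaldehyde | O=Cc1ccc(O)cc1Br | starting material
2 | 2-bromo-4-(methoxymethoxy)benzaldehyde | COCOc1ccc(C=O)c(Br)c1 | intermediate
3 | 2-bromo-1-(dimethoxymethyl)-4-(methoxymethoxy)benzene | COCOc1ccc(C(OC)OC)c(Br)c1 | intermediate
4 | prenyl bromide (1-bromo-3-methylbut-2-ene) | CC(C)=CCBr | starting material
5 | [2-bromo-3-(dimethoxymethyl)-6-(methoxymethoxy)phenyl]lithium | COCOc1ccc(C(OC)OC)c(Br)c1[Li] | intermediate
6 | [2-bromo-3-(dimethoxymethyl)-6-(methoxymethoxy)phenyl]copper | COCOc1ccc(C(OC)OC)c(Br)c1[Cu] | intermediate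
7 | 2-bromo-1-(dimethoxymethyl)-4-(methoxymethoxy)-3-(3-methylbut-2-en-1-yl)benzene | COCOc1ccc(C(OC)OC)c(Br)c1CC=C(C)C | intermediate
8 | 2-bromo-4-(methoxymethoxy)-3-(3-methylbut-2-en-1-yl)benzaldehyde | COCOc1ccc(C=O)c(Br)c1CC=C(C)C | intermediate
9 | rac-1-[2-bromo-4-(methoxymethoxy)-3-(3-methylbut-2-en-1-yl)phenyl]ethan-1-ol | COCOc1ccc(C(C)O)c(Br)c1CC=C(C)C | intermediate
10 | 1-[2-bromo-4-(methoxymethoxy)-3-(3-methylbut-2-en-1-yl)phenyl]ethan-1-one | COCOc1ccc(C(C)=O)c(Br)c1CC=C(C)C | intermediate
11 | methyl 3-bromo-4,5-dihydroxybenzoate | COC(=O)c1cc(O)c(O)c(Br)c1 | starting material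
12 | methyl 3-bromo-4,5-bis(methoxymethoxy)benzoate | COC(=O)c1cc(OCOC)c(OCOC)c(Br)c1 | intermediate
13 | prenylzinc bromide | CC(C)=CC[Zn]Br | intermediate
14 | methyl 3,4-bis(methoxymethoxy)-5-(3-methylbut-2-en-1-yl)benzoate | COC(=O)c1cc(OCOC)c(OCOC)c(CC=C(C)C)c1 | intermediate
15 | 1-[3,4-bis(methoxymethoxy)-5-(3-methylbut-2-en-1-yl)phenyl]-3-[2-bromo-4-(methoxymethoxy)-3-(3-methylbut-2-en-1-yl)phenyl]propane-1,3-dione | CC(C)=CCc1cc(C(=O)CC(=O)c2ccc(OCOC)c(CC=C(C)C)c2Br)cc(OCOC)c1OCOC | intermediate
16 | (3S)-3-[3,4-bis(methoxymethoxy)-5-(3-methylbut-2-en-1-yl)phenyl]-1-[2-bromo-4-(methoxymethoxy)-3-(3-methylbut-2-en-1-yl)phenyl]-3-hydroxypropan-1-one | CC(C)=CCc1cc([C@@H](O)CC(=O)c2ccc(OCOC)c(CC=C(C)C)c2Br)cc(OCOC)c1OCOC | intermediate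
17 | (1S,3S)-1-[3,4-bis(methoxymethoxy)-5-(3-methylbut-2-en-1-yl)phenyl]-3-[2-bromo-4-(methoxymethoxy)-3-(3-methylbut-2-en-1-yl)phenyl]propane-1,3-diol (anti) | CC(C)=CCc1cc([C@@H](O)C[C@H](O)c2ccc(OCOC)c(CC=C(C)C)c2Br)cc(OCOC)c1OCOC | intermediate
18 | (2S,4S)-2-[3,4-bis(methoxymethoxy)-5-(3-methylbut-2-en-1-yl)phenyl]-7-(methoxymethoxy)-8-(3-methylbut-2-en-1-yl)chroman-4-ol (2,4-cis) | CC(C)=CCc1cc([C@@H]2C[C@H](O)c3ccc(OCOC)c(CC=C(C)C)c3O2)cc(OCOC)c1OCOC | intermediate
19 | (2S)-2-[3,4-bis(methoxymethoxy)-5-(3-methylbut-2-en-1-yl)phenyl]-7-(methoxymethoxy)-8-(3-methylbut-2-en-1-yl)chroman-4-one | CC(C)=CCc1cc([C@@H]2CC(=O)c3ccc(OCOC)c(CC=C(C)C)c3O2)cc(OCOC)c1OCOC | intermediate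
20 | (2S)-2-[3,4-dihydroxy-5-(3-methylbut-2-en-1-yl)phenyl]-7-hydroxy-8-(3-methylbut-2-en-1-yl)chroman-4-one | CC(C)=CCc1cc([C@@H]2CC(=O)c3ccc(O)c(CC=C(C)C)c3O2)cc(O)c1O | target

Total steps: 12. Longest linear sequence: 10 steps (steps 1, 2, 3, 4, 5, 8, 9, 10, 11, 12); the ring B branch (steps 6 and 7) joins at step 8.

Steps most likely to fail

Step 10. The hindered, electron-rich C8a–Br bond may resist copper insertion, or an alkoxide may be oxidised while the bromide is reduced away; the free C4 hydroxyl offers the metal a second binding site and could hold it unproductively. The fallback sets out from 17 and returns at 18; it removes the competing alkoxide and moves the ring closure to palladium. Both hydroxyls are silylated (TESOTf, 2,6-lutidine, CH2Cl2, −78 °C) to the bis(triethylsilyl) ether F1. The less hindered C2 silyl ether, which has no ortho substituent beside it, is then cleaved selectively (PPTS, MeOH/CH2Cl2, −10 °C) to the C4-O-triethylsilyl mono-ether F2. With only the C2 alkoxide available, the O1–C8a bond is closed with Pd(OAc)2, 2-(di-tert-butylphosphino)-1,1'-binaphthyl and Cs2CO3 in toluene at 80 °C to the 4-O-triethylsilyl flavan F3. TBAF in THF then frees the C4 hydroxyl to give 18.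

Step 9. The reduction may stall at the hydrogen-bonded enol or at 16, or the second hydride transfer may show poor facial selectivity and give the syn diol. The fallback sets out from 14 and 10 and returns at 17; it sets C2 by an aldol reaction and C4 by internal hydride delivery. Ester 14 is reduced (LiAlH4, THF, 0 °C) to the benzylic alcohol F4 and oxidised (MnO2, CH2Cl2) to the ring B aldehyde F5. Ketone 10 is converted (TMSOTf, Et3N, CH2Cl2, 0 °C) into the trimethylsilyl enol ether F6. A Lewis-base-catalysed Mukaiyama aldol of F6 with F5 (SiCl4, chiral bisphosphoramide of the enantiomer that gives the S carbinol, i-Pr2NEt, CH2Cl2, −78 °C) should give 16, which is isolated here. Evans–Saksena reduction (Me4NBH(OAc)3, MeCN/AcOH, −30 °C) then delivers hydride from the boron bound at the C2 oxygen to give the anti-diol 17.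

Step 3. The ortho-bromoaryllithium may lose LiBr to an aryne, bromine may migrate (halogen dance), or the allylic substitution may run SN2' and give the 1,1-dimethylallyl isomer. The fallback sets out from 1 and returns at 8; it brings in the side chain by sigmatropic rearrangement and olefin metathesis. Phenol 1 is allylated (allyl bromide, K2CO3, acetone) to the allyl ether F7. Aromatic Claisen rearrangement (N,N-diethylaniline, 190 °C) should give 3-allyl-2-bromo-4-hydroxybenzaldehyde F8; the meta bromine is expected to favour migration to C3, and the C5 isomer is removed by chromatography. MOM protection (MOMCl, i-Pr2NEt) gives the MOM ether F9, and cross-metathesis with 2-methyl-2-butene (second-generation Grubbs catalyst, CH2Cl2, 40 °C) turns the allyl group into prenyl, giving 8.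

Further compounds
F1 | step 10 | (1S,3S)-1-[3,4-bis(methoxymethoxy)-5-(3-methylbut-2-en-1-yl)phenyl]-3-[2-bromo-4-(methoxymethoxy)-3-(3-methylbut-2-en-1-yl)phenyl]-1,3-bis(triethylsilyloxy)propane | CC(C)=CCc1cc([C@@H](O[Si](CC)(CC)CC)C[C@H](O[Si](CC)(CC)CC)c2ccc(OCOC)c(CC=C(C)C)c2Br)cc(OCOC)c1OCOC
F2 | step 10 | (1S,3S)-1-[3,4-bis(methoxymethoxy)-5-(3-methylbut-2-en-1-yl)phenyl]-3-[2-bromo-4-(methoxymethoxy)-3-(3-methylbut-2-en-1-yl)phenyl]-3-(triethylsilyloxy)propan-1-ol | CC(C)=CCc1cc([C@@H](O)C[C@H](O[Si](CC)(CC)CC)c2ccc(OCOC)c(CC=C(C)C)c2Br)cc(OCOC)c1OCOC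
F3 | step 10 | (2S,4S)-2-[3,4-bis(methoxymethoxy)-5-(3-methylbut-2-en-1-yl)phenyl]-7-(methoxymethoxy)-8-(3-methylbut-2-en-1-yl)-4-(triethylsilyloxy)chroman | CC(C)=CCc1cc([C@@H]2C[C@H](O[Si](CC)(CC)CC)c3ccc(OCOC)c(CC=C(C)C)c3O2)cc(OCOC)c1OCOC
F4 | step 9 | [3,4-bis(methoxymethoxy)-5-(3-methylbut-2-en-1-yl)phenyl]methanol | OCc1cc(OCOC)c(OCOC)c(CC=C(C)C)c1
F5 | step 9 | 3,4-bis(methoxymethoxy)-5-(3-methylbut-2-en-1-yl)benzaldehyde | O=Cc1cc(OCOC)c(OCOC)c(CC=C(C)C)c1
F6 | step 9 | {1-[2-bromo-4-(methoxymethoxy)-3-(3-methylbut-2-en-1-yl)phenyl]ethenyloxy}trimethylsilane | C=C(O[Si](C)(C)C)c1ccc(OCOC)c(CC=C(C)C)c1Br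
F7 | step 3 | 4-(allyloxy)-2-bromobenzaldehyde | C=CCOc1ccc(C=O)c(Br)c1
F8 | step 3 | 3-allyl-2-bromo-4-hydroxybenzaldehyde | C=CCc1c(O)ccc(C=O)c1Br
F9 | step 3 | 3-allyl-2-bromo-4-(methoxymethoxy)benzaldehyde | C=CCc1c(OCOC)ccc(C=O)c1Br
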